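## The problem

The target is a tris(2,3-dihydrobenzofuran). Rings A, B and C are joined head to tail: C3 of ring A to C4 of ring B, and C3 of ring B to C4 of ring C. C3 of ring C carries the 3,5-dihydroxyphenyl group, every C2 carries a 4-hydroxyphenyl group, and C4 of ring A carries the (E)-3,4-dihydroxystyryl group. Each C3 is therefore a diarylmethine carbon wedged between an ortho-substituted arene and a benzylic ether carbon, and the two inter-ring bonds sit at the most hindered positions. There are six stereocentres in three trans C2/C3 pairs: (2R,3R) in rings A and C, (2S,3S) in ring B. Within a pair C3 can set C2, because C2 is a 4-oxybenzylic ether carbon that ionises and recloses to the trans isomer. Between pairs there is no relay, since the C3 centres are insulated by arene rings, so each C3 needs its own absolute control. The O1–C2 bonds open under strong acid, the catechol stilbene is prone to acid-triggered cyclisation onto the neighbouring electron-rich rings and to oxidation, and ten free phenols rule out late oxidants and strong bases. The feature that invites a benzannulation is the benzene ring of ring B (C3a, C4, C5, C6, C7, C7a): oxygen on C7a and C6, carbon on C3a and C4, hydrogen on C5 and C7. C7a/C7 can come from an ethynyl ether on the C2 oxygen, C3a/C4 from an alkyne on C3 whose far end is C3 of ring A, and C6/C5 from an alkoxyacetylene, so the central ring can be made last, between two finished neighbours.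

## Retrosynthesis

**Phenols and stilbene last.** Target 36 is decaacetate 35 without its acetyl groups. 35 is cut at the bond between C4 of ring A and the styrene carbon, giving aryl chloride 33 and 3,4-diacetoxystyrene 34 (Heck reaction). 33 is the peracetate of octaphenol 32, which is the fully dealkylated form of the key-step product 31. Carrying the styryl group through the route would expose it to the Lewis-acid dealkylation, under which stilbenes next to a dihydrobenzofuran cyclise. Cutting here lets the ethers be cleaved before the alkene exists and leaves only an ammonolysis after it. Chlorine is the one handle that passes unchanged through an organolithium at −78 °C, the copper–boryl steps, the ruthenium catalyst and the dealkylation. The forward steps must achieve oxidative addition into a hindered aryl chloride and an ester cleavage mild enough for a catechol stilbene.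

**Ring B by benzannulation (key disconnection).** In 31 three bonds of the central benzene ring are cut, C7a–C3a, C7–C6 and C5–C4, which also opens the dihydrofuran of ring B. What remains is diyne 29 and ethoxyacetylene 30. In 29 the C2 oxygen of ring B carries an ethynyl group, and C3 carries an alkyne whose far end is C3 of the finished ring A. Each neighbouring cut would have to join an existing arene to a hindered carbon: arylation of a diarylmethine at C3(B)–C3a, or addition to a crowded methide at C4(B)–C3(A). Here the arene does not exist until both hindered carbons are already bonded to slim sp carbons. 29 is simpler by a benzene ring and a heterocycle, yet already holds all six stereocentres. The forward reaction must place ethoxy on C6 and not C5, and must run at room temperature because the 4-methoxybenzylic ethynyl ether is thermally and acid labile.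

**The ethynyl ether.** The O–C(sp) bond of 29 is cut to secondary alcohol 26 and trichloroethylene 27, the two-carbon source. This puts the fragile group in place in the step before it is used. The forward reaction needs a base sequence that does not touch the benzylic propargylic C–H bonds.

**C2–C3 of ring B and the union of the halves.** 26 is cut between C2 and C3 of ring B into 4-methoxybenzaldehyde 18 and allenylboronate 25. 25 is the product of an anti SN2′ borylation of propargylic carbonate 24. Addition through a closed transition state gives the anti alcohol, and anti is what the benzannulation turns into trans because the oxygen is retained. 24 comes from alcohol 23, which is cut at the carbinol–alkyne bond into ring C aldehyde 11 and ring A alkyne 22. This cut is the most convergent one available: both dihydrobenzofurans arrive complete, and the one new carbinol centre, set by a catalyst, is relayed into both centres of ring B. The forward steps need catalyst control in the alkynylation and clean chirality transfer from centre to axis to centre.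

**Ring A alkyne 22.** The O1–C2 bond is cut to phenol alcohol 21, formed in the flask from MOM ether 20 (acid cyclodehydration, trans by way of the benzylic cation). 20 is cut between C2 and C3 into 18 and allenylboronate 19, from carbonate 17, alcohols 16 and 15, and aldehyde 14. 14 comes from 2-chloro-4,6-dimethoxybenzaldehyde 12 through phenol 13. C3 of ring A is thus set on a small molecule by the same chirality transfer, and the crowded C3(A)–C4(B) bond is never made by a coupling, because C4(B) is born in the benzannulation. Closure by cation capture makes the C2 outcome independent of the carbinol configuration.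

**Ring C aldehyde 11.** The formyl group is put on by bromine–lithium exchange of bromide 10. 10 is cut at C2–C3 and O1–C2 into ortho-quinone methide 8 and benzylic sulfonium ylide 9. These come from sulfone 7 and chiral salt 3 (from sulfide 1 and bromide 2). 7 derives from hydroxybenzhydrol 6 and aldehyde 5, made from 2-bromo-4,6-dimethoxybenzaldehyde 4. Ring C's C3 carries an aryl group and no alkyne, so the allenylboron route does not apply. The (4+1) annulation is used here, where the methide is small and its regiochemistry is fixed by the aldehyde carbon of 4.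

## Roads not taken

**Alternative 1: flavanone ring contraction to a ring C carboxylate.** The cut is the C3–C3a bond of ring C. Flavanone triflate A2 would be treated with a diacetoxyiodoarene (trivalent iodine) in acidic trimethyl orthoformate. The benzo carbon migrates from C4 to C3 of the iodane and C4 leaves as the methyl ester, giving trans ester triflate A1.
- Merits: the ring contraction is a known reaction, cheap, and gives the trans ring directly with a triflate at C4 for later coupling. As a single step it is better precedented than the key step chosen here.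
- Weak points: A1 has an ester where ring C needs the 3,5-dimethoxyphenyl group, so the hardest bond of ring C, aryl to a hindered secondary benzylic carbon, is still to be made. The required (2R) configuration means A2 must be made by asymmetric synthesis, and flavanones racemise by retro-oxa-Michael opening under acid. Flavone and isoflavone formation compete. Both inter-ring bonds remain unsolved.
- Comparison: the chosen plan sets against the better precedent the fact that every C3 aryl group is in place from the first C–C bond, and that ring B with both inter-ring bonds is formed in one operation.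

**Alternative 2: twofold phenol dehydrogenation and quinone methide oxa-cyclisation.** The cuts are the O1–C2 bonds of rings B and C. A quinone oxidant would convert the two 4-hydroxybenzyl groups of tetraphenol A4 into para-quinone methides, and the C7a phenols would add in 1,6 fashion to give A3.
- Merits: biomimetic, two rings in one step, trans selectivity as reliable as in the chosen route, and a shorter endgame.
- Weak points: A4 must already hold the diarylmethine centres at C3 of rings B and C in the right absolute sense, together with the C3(B)–C4(C) and C4(B)–C3(A) bonds. The step therefore leaves both the stereochemical and the bond-construction problem to an undefined earlier stage. The oxidant also threatens the finished ring A (dehydrogenation of dihydrobenzofurans to benzofurans) and the electron-rich rings.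
- Comparison: alternative 2 is better in step economy at the end. The chosen plan answers with reagent-controlled construction of each C3 and with no oxidant after the stereocentres exist.

**Alternative 3: ortho-quinone methide and sulfur ylide (4+1) annulation for ring A.** The cuts are C2–C3 and O1–C2 of ring A. Base would convert phenol sulfone A6 into its quinone methide, and a chiral benzylic sulfonium salt of the kind of 3 would supply the ylide, giving bromide A5.
- Merits: a known annulation type, trans-selective, reagent-controlled, and it delivers exactly the halide needed for the Heck reaction. For ring A alone it is shorter than steps 7 to 13 here.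
- Weak points: A6 requires hydroxyalkylation of 3-bromo-5-methoxyphenol A7 at the carbon between OH and Br, one of three doubly activated positions. The methide is flanked by bromine and by the ortho-substituted ring B, so the ylide must add to a very crowded carbon next to resident stereocentres. Rings B and C must still come from elsewhere.
- Comparison: the chosen plan uses the same annulation once (step 5), on the small methide 8. It builds ring A's C3 on a small molecule and lets the crowded C3(A)–C4(B) junction arise as an arene carbon in the benzannulation.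

Key step: step 18

## Route

Assumptions:
- The ligand antipode named, (S,S)-ProPhenol, is taken to give the configurations drawn; if a facial preference on these substrates is the reverse, the mirror-image ligand is used with no other change. The isothiocineole enantiomer is taken to be the one that delivers 10 as drawn.
- 12 and 34 are taken as catalogue compounds (otherwise each is one or two standard steps from 1-chloro-3,5-dimethoxybenzene or 3,4-dihydroxybenzaldehyde).

Abbreviations for two recurring substituents:
- RC = (2R,3R)-3-(3,5-dimethoxyphenyl)-6-methoxy-2-(4-methoxyphenyl)-2,3-dihydro-1-benzofuran-4-yl (ring C unit, bonded through C4).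
- RA = (2R,3R)-4-chloro-6-methoxy-2-(4-methoxyphenyl)-2,3-dihydro-1-benzofuran-3-yl (ring A unit, bonded through C3).

Step 1
Reactants: 1 isothiocineole; 2 4-methoxybenzyl bromide
Product: 3 6-(4-methoxybenzyl)-4,7,7-trimethyl-6-thiabicyclo[3.2.1]octan-6-ium tetrafluoroborate
Conditions: NaBF4, CH2Cl2/H2O, rt
Reagents that add atoms: sodium tetrafluoroborate, [Na+].F[B-](F)(F)F
Why: S-Alkylation of the sulfide by the benzylic bromide with exchange of bromide for the non-nucleophilic tetrafluoroborate, which stops the reverse dealkylation; the bicyclic sulfide should be alkylated on one lone pair only, giving a single sulfonium diastereomer.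

Step 2
Reactants: 4 2-bromo-4,6-dimethoxybenzaldehyde
Product: 5 2-bromo-6-hydroxy-4-methoxybenzaldehyde
Conditions: BCl3, CH2Cl2, −78 → 0 °C; H2O
Reagents that add atoms: none
Why: Chelation-directed ether cleavage: boron binds the formyl oxygen and removes only the methyl group of the ortho methoxy group.

Step 3
Reactants: 5 2-bromo-6-hydroxy-4-methoxybenzaldehyde
Product: 6 3-bromo-2-[(3,5-dimethoxyphenyl)(hydroxy)methyl]-5-methoxyphenol (racemic)
Conditions: 3,5-(MeO)2C6H3MgBr (2.5 equiv), THF, 0 °C → rt; H2O
Reagents that add atoms: 3,5-dimethoxyphenylmagnesium bromide, COc1cc(OC)cc([Mg]Br)c1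
Why: Grignard 1,2-addition to the aldehyde after the first equivalent has removed the phenol proton; the carbinol centre is racemic and is erased when the quinone methide forms in step 5.

Step 4
Reactants: 6 3-bromo-2-[(3,5-dimethoxyphenyl)(hydroxy)methyl]-5-methoxyphenol
Product: 7 3-bromo-2-[(3,5-dimethoxyphenyl)(4-methylbenzenesulfonyl)methyl]-5-methoxyphenol (racemic)
Conditions: p-TolSO2Na, HCO2H/H2O, rt
Reagents that add atoms: sodium 4-methylbenzenesulfinate, [Na+].Cc1ccc(S(=O)[O-])cc1
Why: Acid ionises the electron-rich ortho-hydroxybenzhydrol to its quinone methide and sulfinate adds through sulfur, the usual way to 2-(1-sulfonylalkyl)phenols; the sulfone is a storable quinone methide precursor.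

Step 5
Reactants: 7 3-bromo-2-[(3,5-dimethoxyphenyl)(4-methylbenzenesulfonyl)methyl]-5-methoxyphenol; 3 6-(4-methoxybenzyl)-4,7,7-trimethyl-6-thiabicyclo[3.2.1]octan-6-ium tetrafluoroborate (from the isothiocineole enantiomer that gives the (2R,3R) bromide)
Product: 10 (2R,3R)-4-bromo-3-(3,5-dimethoxyphenyl)-6-methoxy-2-(4-methoxyphenyl)-2,3-dihydro-1-benzofuran, via ortho-quinone methide 8 (not isolated), via sulfonium ylide 9 (not isolated)
Conditions: Cs2CO3, MeCN/CH2Cl2, −20 °C → rt
Reagents that add atoms: none
Why: Base-mediated (4+1) annulation of an ortho-quinone methide with a sulfur ylide: Cs2CO3 releases 8 by 1,4-elimination of sulfinate and 9 by deprotonation of 3, 9 adds to the methide carbon and the phenoxide displaces the sulfide from the anti betaine in a 5-exo-tet closure, which gives the trans ring. The bicyclic sulfide fixes the conformation and open face of the ylide and so sets C2; C3 follows from the anti betaine, as in epoxidations with the same benzylic ylides.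

Step 6
Reactants: 10 (2R,3R)-4-bromo-3-(3,5-dimethoxyphenyl)-6-methoxy-2-(4-methoxyphenyl)-2,3-dihydro-1-benzofuran
Product: 11 (2R,3R)-3-(3,5-dimethoxyphenyl)-6-methoxy-2-(4-methoxyphenyl)-2,3-dihydro-1-benzofuran-4-carbaldehyde
Conditions: n-BuLi, THF, −78 °C; DMF; H2O
Reagents that add atoms: N,N-dimethylformamide, CN(C)C=O
Why: Bromine–lithium exchange at −78 °C is faster than attack on the benzylic C–H bonds, and the aryllithium is formylated by DMF (Bouveault aldehyde synthesis); no stereocentre is involved.

Step 7
Reactants: 12 2-chloro-4,6-dimethoxybenzaldehyde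
Product: 13 2-chloro-6-hydroxy-4-methoxybenzaldehyde
Conditions: BCl3, CH2Cl2, −78 → 0 °C; H2O
Reagents that add atoms: none
Why: The same chelation-directed cleavage of the methoxy group ortho to the formyl group as in step 2.

Step 8
Reactants: 13 2-chloro-6-hydroxy-4-methoxybenzaldehyde
Product: 14 2-chloro-4-methoxy-6-(methoxymethoxy)benzaldehyde
Conditions: MOMCl, i-Pr2NEt, CH2Cl2, 0 °C → rt
Reagents that add atoms: chloromethyl methyl ether, COCCl
Why: O-Alkylation of the phenol as its MOM ether, which is stable to the organozinc, copper–boryl and basic steps and is removed by the acid that closes ring A in step 13.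

Step 9
Reactants: 14 2-chloro-4-methoxy-6-(methoxymethoxy)benzaldehyde
Product: 15 (1S)-1-[2-chloro-4-methoxy-6-(methoxymethoxy)phenyl]-3-(trimethylsilyl)prop-2-yn-1-ol
Conditions: Me3SiC≡CH, Me2Zn, (S,S)-ProPhenol (10 mol%), Ph3PO (20 mol%), toluene, 0 °C → rt
Reagents that add atoms: trimethylsilylacetylene, C#C[Si](C)(C)C
Why: Catalytic asymmetric addition of an alkynylzinc to an aryl aldehyde under dinuclear zinc–ProPhenol control; the catalyst selects the aldehyde face and sets the (S) carbinol, and ortho-substituted aryl aldehydes are good substrates.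

Step 10
Reactants: 15 (1S)-1-[2-chloro-4-methoxy-6-(methoxymethoxy)phenyl]-3-(trimethylsilyl)prop-2-yn-1-ol
Product: 16 (1S)-1-[2-chloro-4-methoxy-6-(methoxymethoxy)phenyl]prop-2-yn-1-ol
Conditions: K2CO3 (cat.), MeOH, rt
Reagents that add atoms: none
Why: Methanolysis of the alkynyl C–Si bond; the carbinol centre is not touched.

Step 11
Reactants: 16 (1S)-1-[2-chloro-4-methoxy-6-(methoxymethoxy)phenyl]prop-2-yn-1-ol
Product: 17 (1S)-1-[2-chloro-4-methoxy-6-(methoxymethoxy)phenyl]prop-2-yn-1-yl methyl carbonate
Conditions: ClCO2Me, pyridine, CH2Cl2, 0 °C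
Reagents that add atoms: methyl chloroformate, COC(=O)Cl
Why: O-Acylation to the propargylic carbonate, the leaving group for the copper-catalysed substitution; the two ortho substituents twist the ring and slow ionisation of this electron-rich benzylic carbonate, which is used at once.

Step 12
Reactants: 17 (1S)-1-[2-chloro-4-methoxy-6-(methoxymethoxy)phenyl]prop-2-yn-1-yl methyl carbonate; 18 4-methoxybenzaldehyde
Product: 20 (1S,2R)-2-[2-chloro-4-methoxy-6-(methoxymethoxy)phenyl]-1-(4-methoxyphenyl)but-3-yn-1-ol, via allenylboronate 19 (not isolated)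
Conditions: CuOt-Bu (10 mol%), Xantphos (10 mol%), B2pin2, THF, rt; silica plug; 18, toluene, 50 °C; H2O
Reagents that add atoms: none
Why: Copper-catalysed γ-selective boryl substitution of a propargylic carbonate (anti SN2′) turns the carbinol centre of 17 into the axis of 19, and 19 adds to 18 through a closed six-membered transition state on the boron side (allenylboration, SE2′). C3 is therefore formed with net inversion relative to the carbonate (chirality transfer) and the aldehyde aryl group lies anti to the propargylic aryl group (anti adduct).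

Step 13
Reactants: 20 (1S,2R)-2-[2-chloro-4-methoxy-6-(methoxymethoxy)phenyl]-1-(4-methoxyphenyl)but-3-yn-1-ol
Product: 22 (2R,3R)-4-chloro-3-ethynyl-6-methoxy-2-(4-methoxyphenyl)-2,3-dihydro-1-benzofuran, via free phenol 21 (not isolated)
Conditions: CF3CO2H, CH2Cl2, 0 °C
Reagents that add atoms: none
Why: Acid removes the MOM group and ionises the 4-methoxybenzylic alcohol; the phenol oxygen captures the cation and closes the five-membered ring with the aryl group trans to the ethynyl group (acid cyclodehydration to 2-aryl-2,3-dihydrobenzofurans). C2 is re-set under kinetic and thermodynamic control because the ring can reopen to the same cation, so only C3, which is not touched, had to be controlled earlier.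

Step 14
Reactants: 11 (2R,3R)-3-(3,5-dimethoxyphenyl)-6-methoxy-2-(4-methoxyphenyl)-2,3-dihydro-1-benzofuran-4-carbaldehyde; 22 (2R,3R)-4-chloro-3-ethynyl-6-methoxy-2-(4-methoxyphenyl)-2,3-dihydro-1-benzofuran
Product: 23 (1S)-3-RA-1-RC-prop-2-yn-1-ol
Conditions: Me2Zn, (S,S)-ProPhenol (20 mol%), Ph3PO (40 mol%), toluene, 0 °C → rt; 22 (1.5 equiv, excess recovered)
Reagents that add atoms: none
Why: The same catalytic asymmetric alkynylzinc addition as in step 9; the stereocentres of both partners are three or more atoms from the reacting carbons, so the catalyst should decide the new (S) carbinol, and any minor epimer is a separable diastereomer.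

Step 15
Reactants: 23 (1S)-3-RA-1-RC-prop-2-yn-1-ol
Product: 24 (1S)-3-RA-1-RC-prop-2-yn-1-yl methyl carbonate
Conditions: ClCO2Me, pyridine, DMAP (cat.), CH2Cl2, 0 °C
Reagents that add atoms: methyl chloroformate, COC(=O)Cl
Why: O-Acylation of the propargylic alcohol; this benzylic position is meta to both ring oxygens and is not prone to ionisation.

Step 16
Reactants: 24 (1S)-3-RA-1-RC-prop-2-yn-1-yl methyl carbonate; 18 4-methoxybenzaldehyde
Product: 26 (1S,2R)-4-RA-2-RC-1-(4-methoxyphenyl)but-3-yn-1-ol, via allenylboronate 25 (not isolated)
Conditions: CuOt-Bu (10 mol%), Xantphos (10 mol%), B2pin2, THF, rt; silica plug; 18, toluene, 60 °C; H2O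
Reagents that add atoms: none
Why: The sequence of step 12 on an internal alkyne: boron enters anti to the carbonate at the alkyne carbon that bears RA, and the trisubstituted allenylboronate 25 adds to 18 through the closed chair-like transition state. C3 of ring B is formed with inversion relative to C1 of 24 and C2 anti to it, both by chirality transfer from the catalyst-set carbinol.

Step 17
Reactants: 26 (1S,2R)-4-RA-2-RC-1-(4-methoxyphenyl)but-3-yn-1-ol; 27 trichloroethylene
Product: 29 (1S,2R)-4-RA-2-RC-1-(ethynyloxy)-1-(4-methoxyphenyl)but-3-yne, via dichlorovinyl ether 28 (not isolated)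
Conditions: KH, THF, 0 °C; 27, −50 °C → rt; n-BuLi (2.4 equiv), −78 → −40 °C; MeOH; filtration through Et3N-washed silica, used at once
Reagents that add atoms: none
Why: One-pot alkynyl ether synthesis from an alcohol and trichloroethylene: the potassium alkoxide adds to dichloroacetylene formed in situ, and n-BuLi converts 28 by elimination and chlorine–lithium exchange into the lithium alkynyl ether, which MeOH protonates. The C–O bond at C2 is never broken, and the vinylic C–H of 28 is far more acidic than the benzylic propargylic C–H bonds.

Step 18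
Reactants: 29 (1S,2R)-4-RA-2-RC-1-(ethynyloxy)-1-(4-methoxyphenyl)but-3-yne; 30 ethoxyacetylene
Product: 31 (2S,3S)-4-RA-3-RC-6-ethoxy-2-(4-methoxyphenyl)-2,3-dihydro-1-benzofuran
Conditions: Cp*RuCl(cod) (10 mol%), 30 (4 equiv, slow addition), ClCH2CH2Cl, rt
Reagents that add atoms: none
Why: Proposed new method: the Cp*RuCl fragment (divalent ruthenium) left after loss of cod binds the ethynyl ether and the internal alkyne of 29 and couples them oxidatively at C7a and C3a, giving a ruthenacyclopentadiene fused to the new dihydrofuran; ethoxyacetylene then adds at the less hindered Ru–C7 end and reductive elimination releases the arene with C7–C6 and C5–C4 formed. The closest known reaction type is the Cp*RuCl(cod)- or RhCl(PPh3)3-catalysed (2+2+2) cycloaddition of 1,6-diynes with monoalkynes, which covers ynamide-tethered diynes (indolines) and diynes whose internal terminus carries a bulky sp3 carbon (C-alkynyl glycosides); an oxygen-tethered ethynyl ether has not been used. The dihydrofuran closes in the oxidative coupling as the five-membered ring fused to the metallacycle, the normal mode for a three-atom tether, and the benzene ring closes by insertion and reductive elimination from the seven-membered ruthenacycle. No stereocentre is made: C2 and C3 of ring B sit in the tether and those of rings A and C are remote, so all six are carried through at room temperature. The selectivity needed is regiochemical, ethoxy on C6 and not C5: the C4 terminus bears the bulky ring A carbon, so the monoalkyne should enter at the unsubstituted C7 end with its substituent pointing away from C4, the meta preference documented for unsymmetrical diynes with this catalyst. Self-trimerisation of 30 is held back by the entropic advantage of the tethered diyne and by slow addition.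

Step 19
Reactants: 31 (2S,3S)-4-RA-3-RC-6-ethoxy-2-(4-methoxyphenyl)-2,3-dihydro-1-benzofuran
Product: 32 octaphenol chloride (31 with all seven methoxy groups and the ethoxy group as OH)
Conditions: BBr3, CH2Cl2, −78 °C → rt; H2O
Reagents that add atoms: none
Why: Lewis-acid cleavage of aryl methyl and ethyl ethers, which has precedent on 2,3-diaryl-dihydrobenzofuran oligomers; the aryl chloride is inert, and any ionisation of an O1–C2 bond recloses to the trans isomer, which is the thermodynamic one. Doing this before the stilbene exists avoids acid-triggered cyclisation of the alkene onto ring B.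

Step 20
Reactants: 32 octaphenol chloride
Product: 33 octaacetate chloride (all eight phenols of 32 as acetates)
Conditions: Ac2O, pyridine, DMAP (cat.), rt
Reagents that add atoms: acetic anhydride, CC(=O)OC(C)=O
Why: Exhaustive O-acetylation; the acetates make the polyphenol soluble and inert toward palladium and are removed under near-neutral conditions.

Step 21
Reactants: 33 octaacetate chloride; 34 3,4-diacetoxystyrene
Product: 35 decaacetate of the target ((E)-stilbene)
Conditions: Pd2(dba)3 (3 mol%), [HP(t-Bu)3]BF4 (12 mol%), Cy2NMe, dioxane, 100 °C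
Reagents that add atoms: none
Why: Heck reaction of an aryl chloride with a styrene under the Pd/P(t-Bu)3/Cy2NMe system developed for hindered and unactivated aryl chlorides; the chloride is meta to two oxygens, which helps oxidative addition, and syn insertion followed by β-hydride elimination gives the (E)-alkene.

Step 22
Reactants: 35 decaacetate of the target
Product: 36 CNP0099535.1
Conditions: NH3 (7 M in MeOH), 0 °C → rt, argon
Reagents that add atoms: none
Why: Ammonolysis of aryl acetates, fast at or below room temperature and free of acid, so the stilbene and the three O1–C2 bonds are not touched; exclusion of oxygen protects the catechol.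

## Compound list

1 | isothiocineole, 4,7,7-trimethyl-6-thiabicyclo[3.2.1]octane (one enantiomer; hand of 1, 3 and 9 not drawn) | CC1CCC2CC1SC2(C)C | starting material
2 | 4-methoxybenzyl bromide | COc1ccc(CBr)cc1 | starting material
3 | 6-(4-methoxybenzyl)-4,7,7-trimethyl-6-thiabicyclo[3.2.1]octan-6-ium tetrafluoroborate (one diastereomer at sulfur, as formed on alkylation) | CC1CCC2CC1[S+](Cc3ccc(OC)cc3)C2(C)C.F[B-](F)(F)F | intermediate
4 | 2-bromo-4,6-dimethoxybenzaldehyde | COc1cc(OC)c(C=O)c(Br)c1 | starting material
5 | 2-bromo-6-hydroxy-4-methoxybenzaldehyde | COc1cc(O)c(C=O)c(Br)c1 | intermediate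
6 | 3-bromo-2-[(3,5-dimethoxyphenyl)(hydroxy)methyl]-5-methoxyphenol (racemic) | COc1cc(O)c(C(O)c2cc(OC)cc(OC)c2)c(Br)c1 | intermediate
7 | 3-bromo-2-[(3,5-dimethoxyphenyl)(4-methylbenzenesulfonyl)methyl]-5-methoxyphenol (racemic) | COc1cc(O)c(C(c2cc(OC)cc(OC)c2)S(=O)(=O)c2ccc(C)cc2)c(Br)c1 | intermediate
8 | ortho-quinone methide, 5-bromo-6-(3,5-dimethoxybenzylidene)-3-methoxycyclohexa-2,4-dien-1-one | COC1=CC(=O)C(=Cc2cc(OC)cc(OC)c2)C(Br)=C1 | intermediate
9 | sulfonium ylide, the 4-methoxybenzylide of 3 | CC1CCC2CC1[S+]([CH-]c3ccc(OC)cc3)C2(C)C | intermediate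
10 | (2R,3R)-4-bromo-3-(3,5-dimethoxyphenyl)-6-methoxy-2-(4-methoxyphenyl)-2,3-dihydro-1-benzofuran (trans; ring C bromide) | Brc1cc(OC)cc2c1[C@@H](c1cc(OC)cc(OC)c1)[C@H](c1ccc(OC)cc1)O2 | intermediate
11 | (2R,3R)-3-(3,5-dimethoxyphenyl)-6-methoxy-2-(4-methoxyphenyl)-2,3-dihydro-1-benzofuran-4-carbaldehyde (ring C aldehyde) | O=Cc1cc(OC)cc2c1[C@@H](c1cc(OC)cc(OC)c1)[C@H](c1ccc(OC)cc1)O2 | intermediate
12 | 2-chloro-4,6-dimethoxybenzaldehyde | COc1cc(OC)c(C=O)c(Cl)c1 | starting material
13 | 2-chloro-6-hydroxy-4-methoxybenzaldehyde | COc1cc(O)c(C=O)c(Cl)c1 | intermediate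
14 | 2-chloro-4-methoxy-6-(methoxymethoxy)benzaldehyde | COCOc1cc(OC)cc(Cl)c1C=O | intermediate
15 | (1S)-1-[2-chloro-4-methoxy-6-(methoxymethoxy)phenyl]-3-(trimethylsilyl)prop-2-yn-1-ol | C[Si](C)(C)C#C[C@H](O)c1c(Cl)cc(OC)cc1OCOC | intermediate
16 | (1S)-1-[2-chloro-4-methoxy-6-(methoxymethoxy)phenyl]prop-2-yn-1-ol | C#C[C@H](O)c1c(Cl)cc(OC)cc1OCOC | intermediate
17 | (1S)-1-[2-chloro-4-methoxy-6-(methoxymethoxy)phenyl]prop-2-yn-1-yl methyl carbonate | C#C[C@H](OC(=O)OC)c1c(Cl)cc(OC)cc1OCOC | intermediate
18 | 4-methoxybenzaldehyde | COc1ccc(C=O)cc1 | starting material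
19 | allenylboronate, 2-{3-[2-chloro-4-methoxy-6-(methoxymethoxy)phenyl]propa-1,2-dien-1-yl}-4,4,5,5-tetramethyl-1,3,2-dioxaborolane (axis as in the SMILES, from anti substitution) | [H]C(c1c(Cl)cc(OC)cc1OCOC)=[C@]=C([H])B1OC(C)(C)C(C)(C)O1 | intermediate
20 | (1S,2R)-2-[2-chloro-4-methoxy-6-(methoxymethoxy)phenyl]-1-(4-methoxyphenyl)but-3-yn-1-ol (anti) | C#C[C@@H]([C@H](O)c1ccc(OC)cc1)c1c(Cl)cc(OC)cc1OCOC | intermediate
21 | free phenol, (1S,2R)-2-(2-chloro-6-hydroxy-4-methoxyphenyl)-1-(4-methoxyphenyl)but-3-yn-1-ol | C#C[C@@H]([C@H](O)c1ccc(OC)cc1)c1c(Cl)cc(OC)cc1O | intermediate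
22 | (2R,3R)-4-chloro-3-ethynyl-6-methoxy-2-(4-methoxyphenyl)-2,3-dihydro-1-benzofuran (trans; ring A alkyne) | C#C[C@@H]1c2c(Cl)cc(OC)cc2O[C@H]1c1ccc(OC)cc1 | intermediate
23 | (1S)-3-RA-1-RC-prop-2-yn-1-ol | O[C@@H](C#C[C@@H]4c5c(Cl)cc(OC)cc5O[C@H]4c4ccc(OC)cc4)c2cc(OC)cc3c2[C@@H](c2cc(OC)cc(OC)c2)[C@H](c2ccc(OC)cc2)O3 | intermediate
24 | (1S)-3-RA-1-RC-prop-2-yn-1-yl methyl carbonate | COC(=O)O[C@@H](C#C[C@@H]4c5c(Cl)cc(OC)cc5O[C@H]4c4ccc(OC)cc4)c2cc(OC)cc3c2[C@@H](c2cc(OC)cc(OC)c2)[C@H](c2ccc(OC)cc2)O3 | intermediate
25 | allenylboronate, 2-(1-RA-3-RC-propa-1,2-dien-1-yl)-4,4,5,5-tetramethyl-1,3,2-dioxaborolane (axis as in the SMILES) | [H]C(c2cc(OC)cc3c2[C@@H](c2cc(OC)cc(OC)c2)[C@H](c2ccc(OC)cc2)O3)=[C@]=C([C@@H]4c5c(Cl)cc(OC)cc5O[C@H]4c4ccc(OC)cc4)B1OC(C)(C)C(C)(C)O1 | intermediate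
26 | (1S,2R)-4-RA-2-RC-1-(4-methoxyphenyl)but-3-yn-1-ol (anti) | COc1ccc([C@@H](O)[C@H](C#C[C@@H]4c5c(Cl)cc(OC)cc5O[C@H]4c4ccc(OC)cc4)c2cc(OC)cc3c2[C@@H](c2cc(OC)cc(OC)c2)[C@H](c2ccc(OC)cc2)O3)cc1 | intermediate
27 | trichloroethylene | ClC=C(Cl)Cl | starting material
28 | (E)-1,2-dichloroethenyl ether of 26 | COc1ccc([C@@H](O/C(Cl)=C\Cl)[C@H](C#C[C@@H]4c5c(Cl)cc(OC)cc5O[C@H]4c4ccc(OC)cc4)c2cc(OC)cc3c2[C@@H](c2cc(OC)cc(OC)c2)[C@H](c2ccc(OC)cc2)O3)cc1 | intermediate
29 | ethynyl ether of 26, (1S,2R)-4-RA-2-RC-1-(ethynyloxy)-1-(4-methoxyphenyl)but-3-yne | COc1ccc([C@@H](OC#C)[C@H](C#C[C@@H]4c5c(Cl)cc(OC)cc5O[C@H]4c4ccc(OC)cc4)c2cc(OC)cc3c2[C@@H](c2cc(OC)cc(OC)c2)[C@H](c2ccc(OC)cc2)O3)cc1 | intermediate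
30 | ethoxyacetylene | CCOC#C | starting material
31 | (2S,3S)-4-RA-3-RC-6-ethoxy-2-(4-methoxyphenyl)-2,3-dihydro-1-benzofuran (ring A 2R,3R; ring B 2S,3S; ring C 2R,3R; all trans) | COc1ccc([C@H]2Oc3cc(OCC)cc([C@@H]4c5c(Cl)cc(OC)cc5O[C@H]4c4ccc(OC)cc4)c3[C@@H]2c2cc(OC)cc3c2[C@@H](c2cc(OC)cc(OC)c2)[C@H](c2ccc(OC)cc2)O3)cc1 | intermediate
32 | octaphenol chloride (31 with all eight ether groups as OH) | Oc1ccc([C@H]2Oc3cc(O)cc([C@@H]4c5c(Cl)cc(O)cc5O[C@H]4c4ccc(O)cc4)c3[C@@H]2c2cc(O)cc3c2[C@@H](c2cc(O)cc(O)c2)[C@H](c2ccc(O)cc2)O3)cc1 | intermediate
33 | octaacetate chloride (octa-O-acetyl 32) | CC(=O)Oc1ccc([C@H]2Oc3cc(OC(C)=O)cc([C@@H]4c5c(Cl)cc(OC(C)=O)cc5O[C@H]4c4ccc(OC(C)=O)cc4)c3[C@@H]2c2cc(OC(C)=O)cc3c2[C@@H](c2cc(OC(C)=O)cc(OC(C)=O)c2)[C@H](c2ccc(OC(C)=O)cc2)O3)cc1 | intermediate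
34 | 3,4-diacetoxystyrene (4-ethenyl-1,2-phenylene diacetate) | C=Cc1ccc(OC(C)=O)c(OC(C)=O)c1 | starting material
35 | decaacetate of the target (33 with (E)-2-(3,4-diacetoxyphenyl)ethenyl in place of Cl) | CC(=O)Oc1ccc([C@H]2Oc3cc(OC(C)=O)cc([C@@H]4c5c(/C=C/c6ccc(OC(C)=O)c(OC(C)=O)c6)cc(OC(C)=O)cc5O[C@H]4c4ccc(OC(C)=O)cc4)c3[C@@H]2c2cc(OC(C)=O)cc3c2[C@@H](c2cc(OC(C)=O)cc(OC(C)=O)c2)[C@H](c2ccc(OC(C)=O)cc2)O3)cc1 | intermediate
36 | CNP0099535.1 (ring A 2R,3R; ring B 2S,3S; ring C 2R,3R; E-stilbene) | Oc1ccc([C@H]2Oc3cc(O)cc([C@@H]4c5c(/C=C/c6ccc(O)c(O)c6)cc(O)cc5O[C@H]4c4ccc(O)cc4)c3[C@@H]2c2cc(O)cc3c2[C@@H](c2cc(O)cc(O)c2)[C@H](c2ccc(O)cc2)O3)cc1 | target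

## Step count and least certain steps

Total: 22 steps. Longest linear sequence: 16 steps (steps 7 to 22); the ring C branch (steps 1 to 6) joins at step 14.

**Step 18 (key step).** The most likely failure is loss of the ethynyl ether before it cyclises: acid-triggered ionisation of the 4-methoxybenzylic C–O bond, or sigmatropic rearrangement to a ketene. Oxidative coupling slowed by the bulky ring A terminus would let 30 oligomerise. The polarity of 30 could also override the steric preference and put ethoxy on C5.
Fallback, with a temporary boron tether in place of the ethynyl ether: alcohol 26 is transesterified with diisopropyl ethynylboronate to the mixed ethynylboronate F1. Cp*RuCl(cod) and 30 then give the cyclic arylboronate F2 by the known boron-tethered diyne–alkyne cycloaddition, with the same regiochemical logic. Alkaline H2O2 oxidises the C–B bond to give the phenol alcohol F3, and CF3CO2H closes ring B by the cyclodehydration used in step 13 (trans), returning to the route at 31.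

**Step 17.** Deprotonation at the benzylic propargylic C–H bonds (C3 of ring B, C3 of ring A) by KH or n-BuLi, followed by β-elimination of the oxygen substituent, is the main danger. Retro-propargylation of the potassium alkoxide is a second.
Fallback without a metal hydride: 26 is formylated with acetic formic anhydride to the formate F4 and converted with CBr4/PPh3 into the 2,2-dibromoethenyl ether F5. Bromine–lithium exchange with n-BuLi at −100 °C, which outruns C–H deprotonation, and rearrangement give the lithium alkynyl ether, rejoining at 29.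

**Step 5.** Poor control of the ylide face, or leakage through the syn betaine to the cis isomer (whose C3 has the opposite sense), would lower the enantiomeric purity of ring C. Dealkylation of the electron-rich sulfonium salt is a further loss channel.
Fallback by resolution: 7 is annulated with the achiral (4-methoxybenzyl)dimethylsulfonium tetrafluoroborate F6 to the racemate, the mirror image being the (2S,3S) bromide F7. The enantiomers are parted by preparative chromatography on a chiral stationary phase and the route is rejoined at 10.

**Step 16 (and its smaller counterpart, step 12).** Slow addition of the hindered, α-branched allenylboronate 25 to an electron-rich aldehyde could allow protodeboronation and erosion of the anti selectivity. In step 12 the risk is ionisation of the electron-rich carbonate 17 with loss of configuration.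
Fallback by palladium/zinc umpolung: from 24 (or 17), zerovalent palladium formed from Pd(OAc)2 and PPh3 opens the carbonate to an allenylpalladium, Et2Zn converts it into the allenylzinc, and this adds to 18 at −20 °C in the same anti sense with the same net inversion. The route is rejoined at 26 (or 20); this detour makes no compound outside the list (F0).

**Step 21.** Slow oxidative addition into the hindered aryl chloride at a temperature at which 34 polymerises is the likely problem.
Fallback by Suzuki–Miyaura coupling with the alkene geometry fixed beforehand: 34 and vinylboronic acid pinacol ester undergo cross-metathesis with the second-generation Grubbs catalyst to the (E)-alkenylboronate F8. F8 is coupled with 33 using Pd(OAc)2/SPhos and K3PO4. Any acetate lost to the base is of no consequence, because step 22 removes them all; the route is rejoined at 35.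

## Further compounds

F1 | step 18 | (ethynyl)(isopropoxy)boryl ether of 26 | COc1ccc([C@@H](OB(OC(C)C)C#C)[C@H](C#C[C@@H]4c5c(Cl)cc(OC)cc5O[C@H]4c4ccc(OC)cc4)c2cc(OC)cc3c2[C@@H](c2cc(OC)cc(OC)c2)[C@H](c2ccc(OC)cc2)O3)cc1
F2 | step 18 | cyclic arylboronate, the analogue of 31 with a six-membered C7a–B(O-i-Pr)–O–C2 ring | COc1ccc([C@H]2OB(OC(C)C)c3cc(OCC)cc([C@@H]4c5c(Cl)cc(OC)cc5O[C@H]4c4ccc(OC)cc4)c3[C@@H]2c2cc(OC)cc3c2[C@@H](c2cc(OC)cc(OC)c2)[C@H](c2ccc(OC)cc2)O3)cc1
F3 | step 18 | phenol alcohol, 31 with the O1–C2 bond of ring B opened (C7a–OH and C2–OH) | COc1ccc([C@@H](O)[C@H](c3c(O)cc(OCC)cc3[C@@H]4c5c(Cl)cc(OC)cc5O[C@H]4c4ccc(OC)cc4)c2cc(OC)cc3c2[C@@H](c2cc(OC)cc(OC)c2)[C@H](c2ccc(OC)cc2)O3)cc1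
F4 | step 17 | formate of 26 | COc1ccc([C@@H](OC=O)[C@H](C#C[C@@H]4c5c(Cl)cc(OC)cc5O[C@H]4c4ccc(OC)cc4)c2cc(OC)cc3c2[C@@H](c2cc(OC)cc(OC)c2)[C@H](c2ccc(OC)cc2)O3)cc1
F5 | step 17 | 2,2-dibromoethenyl ether of 26 | COc1ccc([C@@H](OC=C(Br)Br)[C@H](C#C[C@@H]4c5c(Cl)cc(OC)cc5O[C@H]4c4ccc(OC)cc4)c2cc(OC)cc3c2[C@@H](c2cc(OC)cc(OC)c2)[C@H](c2ccc(OC)cc2)O3)cc1
F6 | step 5 | (4-methoxybenzyl)dimethylsulfonium tetrafluoroborate | COc1ccc(C[S+](C)C)cc1.F[B-](F)(F)F
F7 | step 5 | (2S,3S)-4-bromo-3-(3,5-dimethoxyphenyl)-6-methoxy-2-(4-methoxyphenyl)-2,3-dihydro-1-benzofuran | Brc1cc(OC)cc2c1[C@H](c1cc(OC)cc(OC)c1)[C@@H](c1ccc(OC)cc1)O2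
F0 | step 16 | none | none
F8 | step 21 | (E)-2-(3,4-diacetoxyphenyl)ethenylboronic acid pinacol ester | CC(=O)Oc1ccc(/C=C/B2OC(C)(C)C(C)(C)O2)cc1OC(C)=O
A1 | alternative 1 | methyl (2R,3R)-6-methoxy-2-(4-methoxyphenyl)-4-(trifluoromethanesulfonyloxy)-2,3-dihydro-1-benzofuran-3-carboxylate | O=S(=O)(Oc1cc(OC)cc2c1[C@@H](C(=O)OC)[C@H](c1ccc(OC)cc1)O2)C(F)(F)F
A2 | alternative 1 | (2R)-7-methoxy-2-(4-methoxyphenyl)-4-oxo-3,4-dihydro-2H-chromen-5-yl trifluoromethanesulfonate | COc1ccc([C@H]2CC(=O)c3c(OS(=O)(=O)C(F)(F)F)cc(OC)cc3O2)cc1
A3 | alternative 2 | tris(dihydrobenzofuran) bromide with free 4-hydroxyphenyl groups on rings B and C | Oc1ccc([C@H]2Oc3cc(OC)cc([C@@H]4c5c(Br)cc(OC)cc5O[C@H]4c4ccc(OC)cc4)c3[C@@H]2c2cc(OC)cc3c2[C@@H](c2cc(OC)cc(OC)c2)[C@H](c2ccc(O)cc2)O3)cc1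
A4 | alternative 2 | tetraphenol with rings B and C open (two 4-hydroxybenzyl groups, two C7a phenols) | Oc1ccc(C[C@H](c3c(O)cc(OC)cc3[C@@H]4c5c(Br)cc(OC)cc5O[C@H]4c4ccc(OC)cc4)c2cc(OC)cc(O)c2[C@@H](c2cc(OC)cc(OC)c2)Cc2ccc(O)cc2)cc1
A5 | alternative 3 | permethylated tris(dihydrobenzofuran) with bromine at C4 of ring A | COc1ccc([C@H]2Oc3cc(OC)cc([C@@H]4c5c(Br)cc(OC)cc5O[C@H]4c4ccc(OC)cc4)c3[C@@H]2c2cc(OC)cc3c2[C@@H](c2cc(OC)cc(OC)c2)[C@H](c2ccc(OC)cc2)O3)cc1
A6 | alternative 3 | ring A phenol sulfone on the ring B–C unit (4-methylbenzenesulfonyl taken as the sulfonyl group) | COc1ccc([C@H]2Oc3cc(OC)cc(C(c4c(O)cc(OC)cc4Br)S(=O)(=O)c4ccc(C)cc4)c3[C@@H]2c2cc(OC)cc3c2[C@@H](c2cc(OC)cc(OC)c2)[C@H](c2ccc(OC)cc2)O3)cc1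
A7 | alternative 3 | 3-bromo-5-methoxyphenol | COc1cc(O)cc(Br)c1
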